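The target is cut at the C8–C9 bond of the seven-membered ring (C1, C5, C6, C7, C8, C9, C10). In that ring the oxygen-bearing C8 and the methyl-bearing C10, itself attached to the tertiary carbinol C1, flank one unsubstituted carbon, C9. With C10 drawn as C10=CH2 this is a homoallylic alcohol, the product pattern of a carbonyl–ene reaction. One Lewis-acid type-two ene cyclisation therefore joins a C8 aldehyde to the isopropenyl group on C1, closing the seven-membered ring, creating the C8 carbinol and leaving the C10 methylene for hydroxyl-directed hydrogenation. Its precursor is a cyclopentenone (ring C1–C5) carrying a silyl-protected C1 isopropenyl carbinol and, on C5, the chain C6(OTBS)–C7(CMe2OAc)–C8HO.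

Key step: step 13

Locants (guaiane numbering, used in all names): five-membered ring C1–C5, with C1 the ring-fusion carbinol, C3 the ketone and C4=C5 the enone alkene; seven-membered ring C1, C5, C6 (CH–O), C7 (CH–C11), C8 (CH–O), C9 (CH2), C10 (bearing C14); C11 is the CMe2O carbon. NAP = naphthalen-2-ylmethyl.

Remark on the chemistry: the ester is the (Z)-2-methylbut-2-enoate (angelate). NAP on O8, TBS on O6 and TMS on O1 are chosen so that each can be removed without touching the others.

Step 1
Reactants: 1 prenol (3-methylbut-2-en-1-ol)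
Product: 2 (R)-(3,3-dimethyloxiran-2-yl)methanol
Conditions: Ti(OiPr)4 (10 mol %), D-(−)-diethyl tartrate (12 mol %), t-BuOOH, 4 Å MS, CH2Cl2, −20 °C
Reagents that add atoms: tert-butyl hydroperoxide, CC(C)(C)OO
Why: Sharpless asymmetric epoxidation of a primary allylic alcohol, in which the D-(−)-tartrate–titanium catalyst should deliver oxygen to the alkene face that gives the 2R epoxy alcohol, fixing the centre that becomes C7.

Step 2
Reactants: 2 (R)-(3,3-dimethyloxiran-2-yl)methanol
Product: 3 (R)-3,3-dimethyl-2-[(naphthalen-2-ylmethoxy)methyl]oxirane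
Conditions: NaH, 2-(bromomethyl)naphthalene, Bu4NI (cat.), THF, 0 °C → rt
Reagents that add atoms: 2-(bromomethyl)naphthalene, BrCc1ccc2ccccc2c1
Why: Williamson etherification of the primary alkoxide under aprotic, cold conditions where Payne rearrangement is slow, installing an ether that later leaves with DDQ in the presence of silyl ethers.

Step 3
Reactants: 3 (R)-3,3-dimethyl-2-[(naphthalen-2-ylmethoxy)methyl]oxirane; 4 vinylmagnesium bromide
Product: 5 (3S)-2-methyl-3-[(naphthalen-2-ylmethoxy)methyl]pent-4-en-2-ol
Conditions: vinylMgBr, CuI (10 mol %), THF, −40 → 0 °C; aq NH4Cl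
Reagents that add atoms: none
Why: Copper-catalysed Grignard opening of a trisubstituted epoxide by SN2 attack at the less substituted carbon with inversion, which places the vinyl group (future C6) on C7 and frees the tertiary C11 hydroxyl.

Step 4
Reactants: 5 (3S)-2-methyl-3-[(naphthalen-2-ylmethoxy)methyl]pent-4-en-2-ol
Product: 6 (3S)-2-methyl-3-[(naphthalen-2-ylmethoxy)methyl]pent-4-en-2-yl acetate
Conditions: Ac2O, Et3N, DMAP, CH2Cl2, rt → 40 °C
Reagents that add atoms: acetic anhydride, CC(=O)OC(C)=O
Why: DMAP-catalysed acyl transfer (Steglich-type acetylation) is the standard way to esterify a tertiary alcohol and installs the C11 acetate of the target before the fragments are joined.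

Step 5
Reactants: 6 (3S)-2-methyl-3-[(naphthalen-2-ylmethoxy)methyl]pent-4-en-2-yl acetate
Product: 7 (2S)-3-acetoxy-3-methyl-2-[(naphthalen-2-ylmethoxy)methyl]butanal
Conditions: OsO4 (2 mol %), NaIO4, 2,6-lutidine, dioxane/H2O, rt; used without storage
Reagents that add atoms: sodium periodate, [Na+].[O-]I(=O)(=O)=O (terminal source of the aldehyde oxygen, relayed through osmium tetroxide, O=[Os](=O)(=O)=O)
Why: Lemieux–Johnson cleavage (osmium-catalysed dihydroxylation, then periodate glycol cleavage) of the only alkene under lutidine buffering should spare the naphthalene ring and leave the α-centre of the β-acetoxy aldehyde intact.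

Step 6
Reactants: 8 cyclotene (2-hydroxy-3-methylcyclopent-2-en-1-one)
Product: 9 2-methyl-5-oxocyclopent-1-en-1-yl trifluoromethanesulfonate
Conditions: Tf2O, pyridine, CH2Cl2, −78 → 0 °C
Reagents that add atoms: triflic anhydride, O=S(=O)(OS(=O)(=O)C(F)(F)F)C(F)(F)F
Why: O-sulfonylation of the single stable enol of the 1,2-dione gives the alkenyl triflate with the leaving group on the future C5 and the ketone on the future C1.

Step 7
Reactants: 7 (2S)-3-acetoxy-3-methyl-2-[(naphthalen-2-ylmethoxy)methyl]butanal; 9 2-methyl-5-oxocyclopent-1-en-1-yl trifluoromethanesulfonate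
Product: 10 2-[(1R,2R)-3-acetoxy-1-hydroxy-3-methyl-2-[(naphthalen-2-ylmethoxy)methyl]butyl]-3-methylcyclopent-2-en-1-one (6R,7R)
Conditions: CrCl2 (5 equiv), NiCl2 (2 mol %), DMF, rt
Reagents that add atoms: none
Why: Nozaki–Hiyama–Kishi coupling, in which zerovalent nickel inserts into the C–OTf bond and the derived alkenylchromium adds to the aldehyde only, with C6 set by Felkin–Anh addition anti to the bulky CMe2OAc group on C7 (a chelate through the C8 ether oxygen predicts the same face).

Step 8
Reactants: 10 the (6R,7R) hydroxy enone; 11 isopropenylmagnesium bromide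
Product: 12 (1R)-2-[(1R,2R)-3-acetoxy-1-hydroxy-3-methyl-2-[(naphthalen-2-ylmethoxy)methyl]butyl]-3-methyl-1-(prop-1-en-2-yl)cyclopent-2-en-1-ol (1R,6R,7R)
Conditions: isopropenylMgBr (3.5 equiv), THF, −78 → −40 °C; aq NH4Cl
Reagents that add atoms: none
Why: Chelation-controlled 1,2-addition of a Grignard reagent, in which the C6 magnesium alkoxide and the C1 carbonyl form a planar six-membered chelate so that the nucleophile enters C1 on the face opposite the C7 substituent (the allylic-strain conformer exposes the same face), while the fully substituted β-carbon excludes conjugate addition and the low temperature protects the acetate.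

Step 9
Reactants: 12 the (1R,6R,7R) diol
Product: 14 (1R,6R,7R)-C6-TBS C1-TMS bis-silyl ether of diol 12, via C6 mono-TBS ether 13 (not isolated)
Conditions: TBSOTf (1.1 equiv), 2,6-lutidine, CH2Cl2, −78 °C; then TMSOTf, −78 → 0 °C
Reagents that add atoms: tert-butyldimethylsilyl triflate, CC(C)(C)[Si](C)(C)OS(=O)(=O)C(F)(F)F; trimethylsilyl triflate, C[Si](C)(C)OS(=O)(=O)C(F)(F)F
Why: Silyl triflate silylation under lutidine buffering differentiates the two hydroxyls by size, the secondary C6–OH taking the bulky TBS group at −78 °C and the tertiary C1–OH only the small TMS group added afterwards.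

Step 10
Reactants: 14 the bis-silyl ether
Product: 15 (4R)-3-[(1R,2R)-3-acetoxy-1-(tert-butyldimethylsilyloxy)-3-methyl-2-[(naphthalen-2-ylmethoxy)methyl]butyl]-2-methyl-4-(prop-1-en-2-yl)-4-(trimethylsilyloxy)cyclopent-2-en-1-one (C3 ketone; 1R,6R,7R)
Conditions: CrO3, 3,5-dimethylpyrazole, CH2Cl2, −20 °C
Reagents that add atoms: chromium trioxide, O=[Cr](=O)=O
Why: Allylic oxidation of a cyclopentene ring methylene to the enone with the CrO3–3,5-dimethylpyrazole complex should occur at C3, the only secondary allylic C–H position (C2 is not allylic, C1 is quaternary and C6–H is shielded by its silyl ether).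

Step 11
Reactants: 15 the C3 ketone
Product: 16 (4R)-3-[(1R,2R)-3-acetoxy-1-(tert-butyldimethylsilyloxy)-2-(hydroxymethyl)-3-methylbutyl]-2-methyl-4-(prop-1-en-2-yl)-4-(trimethylsilyloxy)cyclopent-2-en-1-one (C8 alcohol)
Conditions: DDQ, CH2Cl2/pH 7 buffer, 0 °C → rt
Reagents that add atoms: none
Why: Oxidative cleavage of an arylmethyl ether by DDQ (benzylic hydride abstraction, then hydrolysis of the oxocarbenium ion) under buffered conditions should leave the TMS and TBS ethers, the acetate and the alkenes untouched.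

Step 12
Reactants: 16 the C8 alcohol
Product: 17 (2R,3R)-2-(2-acetoxypropan-2-yl)-3-(tert-butyldimethylsilyloxy)-3-[(5R)-2-methyl-3-oxo-5-(prop-1-en-2-yl)-5-(trimethylsilyloxy)cyclopent-1-en-1-yl]propanal (C8 aldehyde; 1R,6R,7R)
Conditions: Dess–Martin periodinane, NaHCO3, CH2Cl2, 0 °C → rt; used at once
Reagents that add atoms: none
Why: Dess–Martin oxidation of the primary alcohol is neutral when buffered, so C7 should not epimerise and neither β-leaving group (OAc on C11, OTBS on C6) should eliminate.

Step 13
Reactants: 17 the C8 aldehyde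
Product: 18 (1R,6R,7R,8R)-11-acetoxy-6-(tert-butyldimethylsilyloxy)-8-hydroxy-1-(trimethylsilyloxy)guaia-4,10(14)-dien-3-one
Conditions: Me2AlCl (3 equiv), CH2Cl2, −78 → −30 °C; aq Rochelle salt
Reagents that add atoms: none
Why: Me2AlCl binds the C8 aldehyde oxygen, the terminal carbon C9 of the isopropenyl group attacks C8 and a hydrogen of the isopropenyl methyl passes to oxygen through a six-centre array, so the π bond moves to C10=C14 and the alkoxide stays on aluminium with loss of methane. This is a Lewis-acid-promoted intramolecular type-two carbonyl–ene reaction, a known way to close six- and seven-membered rings. The seven-membered ring (C8, C9, C10, C1, C5, C6, C7) closes with both alkene carbons inside the new ring (endo to the alkene) and the carbonyl oxygen outside it (exo to C=O). The new C8 centre is controlled by C7: in the chair-like bicyclic transition state the CMe2OAc group sits pseudoequatorial, anti to the forming C8–C9 bond (Felkin–Anh sense), and the aluminium-bound oxygen must be pseudoaxial to reach the methyl hydrogen, which places C8–O cis to the C7 side chain and to C6–OTBS. The step needs reaction at the isopropenyl group only and one ene regiochemistry, which the substrate secures because the C3 ketone deactivates C4=C5, quaternary C1 leaves the methyl as the only hydrogen donor, the C1 silyl ether blocks lactol formation and the non-chelating silyl and acetate groups leave Felkin control in charge.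

Step 14
Reactants: 18 the C8 alcohol (ene product); 19 angelic acid
Product: 21 (1R,6R,7R,8R)-11-acetoxy-8-angeloyloxy-6-(tert-butyldimethylsilyloxy)-1-(trimethylsilyloxy)guaia-4,10(14)-dien-3-one, via angelic 2,4,6-trichlorobenzoic anhydride 20 (not isolated)
Conditions: 19, 2,4,6-Cl3C6H2COCl, Et3N, toluene, rt; then 18, toluene, 80 °C
Reagents that add atoms: none
Why: Yamaguchi esterification through the mixed trichlorobenzoic anhydride, run without DMAP in hot toluene because nucleophilic catalysts isomerise angelates to tiglates, acylates O8 with retention at C8.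

Step 15
Reactants: 21 the C8 angelate
Product: 22 (1R,6R,7R,8R)-11-acetoxy-8-angeloyloxy-6-(tert-butyldimethylsilyloxy)-1-hydroxyguaia-4,10(14)-dien-3-one
Conditions: PPTS, MeOH, 0 °C
Reagents that add atoms: none
Why: Acid-catalysed methanolysis removes the trimethylsilyl ether, which is far more labile than the hindered secondary TBS ether, so only the C1 hydroxyl is released.

Step 16
Reactants: 22 the C1 alcohol
Product: 23 (1R,6R,7R,8R,10S)-11-acetoxy-8-angeloyloxy-6-(tert-butyldimethylsilyloxy)-1-hydroxyguai-4-en-3-one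
Conditions: H2 (1 atm), [Ir(cod)(PCy3)(py)]PF6 (5 mol %), CH2Cl2, 0 °C → rt
Reagents that add atoms: none
Why: Hydroxyl-directed homogeneous hydrogenation, in which the C1 hydroxyl binds the cationic iridium catalyst and hydrogen reaches the neighbouring 1,1-disubstituted alkene from the ring face of that hydroxyl, placing the C10 methyl trans to C1–OH, while the conjugated enone and angelate alkenes should react much more slowly.

Step 17
Reactants: 23 the C6 silyl ether
Product: 24 (1R,6R,7S,8R,10S)-11-acetoxy-8-angeloyloxy-1,6-dihydroxyguai-4-en-3-one (target, CNP0273287.1)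
Conditions: HF·pyridine, pyridine, THF, 0 °C → rt
Reagents that add atoms: none
Why: Fluoride-mediated cleavage of the silyl ether under mildly acidic HF·pyridine avoids the base-induced acyl migration and retro-aldol opening of the β-hydroxy ketone that basic fluoride could cause.

Compound list
1 | prenol (3-methylbut-2-en-1-ol) | CC(C)=CCO | starting material
2 | (R)-(3,3-dimethyloxiran-2-yl)methanol | OC[C@H]1OC1(C)C | intermediate
3 | (R)-3,3-dimethyl-2-[(naphthalen-2-ylmethoxy)methyl]oxirane | CC1(C)O[C@@H]1COCc1ccc2ccccc2c1 | intermediate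
4 | vinylmagnesium bromide | C=C[Mg]Br | starting material
5 | (3S)-2-methyl-3-[(naphthalen-2-ylmethoxy)methyl]pent-4-en-2-ol | C=C[C@@H](COCc1ccc2ccccc2c1)C(C)(C)O | intermediate
6 | (3S)-2-methyl-3-[(naphthalen-2-ylmethoxy)methyl]pent-4-en-2-yl acetate | C=C[C@@H](COCc1ccc2ccccc2c1)C(C)(C)OC(C)=O | intermediate
7 | (2S)-3-acetoxy-3-methyl-2-[(naphthalen-2-ylmethoxy)methyl]butanal | O=C[C@@H](COCc1ccc2ccccc2c1)C(C)(C)OC(C)=O | intermediate
8 | cyclotene (2-hydroxy-3-methylcyclopent-2-en-1-one) | CC1=C(O)C(=O)CC1 | starting material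
9 | 2-methyl-5-oxocyclopent-1-en-1-yl trifluoromethanesulfonate | CC1=C(OS(=O)(=O)C(F)(F)F)C(=O)CC1 | intermediate
10 | 2-[(1R,2R)-3-acetoxy-1-hydroxy-3-methyl-2-[(naphthalen-2-ylmethoxy)methyl]butyl]-3-methylcyclopent-2-en-1-one | CC1=C([C@H](O)[C@@H](COCc2ccc3ccccc3c2)C(C)(C)OC(C)=O)C(=O)CC1 | intermediate
11 | isopropenylmagnesium bromide | CC(=C)[Mg]Br | starting material
12 | (1R)-2-[(1R,2R)-3-acetoxy-1-hydroxy-3-methyl-2-[(naphthalen-2-ylmethoxy)methyl]butyl]-3-methyl-1-(prop-1-en-2-yl)cyclopent-2-en-1-ol | CC1=C([C@H](O)[C@@H](COCc2ccc3ccccc3c2)C(C)(C)OC(C)=O)[C@](O)(C(C)=C)CC1 | intermediate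
13 | C6 mono-TBS ether of 12 (C1–OH free; 1R,6R,7R) | CC1=C([C@H](O[Si](C)(C)C(C)(C)C)[C@@H](COCc2ccc3ccccc3c2)C(C)(C)OC(C)=O)[C@](O)(C(C)=C)CC1 | intermediate
14 | C6-TBS, C1-TMS bis-silyl ether of 12 (1R,6R,7R) | CC1=C([C@H](O[Si](C)(C)C(C)(C)C)[C@@H](COCc2ccc3ccccc3c2)C(C)(C)OC(C)=O)[C@](O[Si](C)(C)C)(C(C)=C)CC1 | intermediate
15 | (4R)-3-[(1R,2R)-3-acetoxy-1-(tert-butyldimethylsilyloxy)-3-methyl-2-[(naphthalen-2-ylmethoxy)methyl]butyl]-2-methyl-4-(prop-1-en-2-yl)-4-(trimethylsilyloxy)cyclopent-2-en-1-one | CC1=C([C@H](O[Si](C)(C)C(C)(C)C)[C@@H](COCc2ccc3ccccc3c2)C(C)(C)OC(C)=O)[C@](O[Si](C)(C)C)(C(C)=C)CC1=O | intermediate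
16 | (4R)-3-[(1R,2R)-3-acetoxy-1-(tert-butyldimethylsilyloxy)-2-(hydroxymethyl)-3-methylbutyl]-2-methyl-4-(prop-1-en-2-yl)-4-(trimethylsilyloxy)cyclopent-2-en-1-one | CC1=C([C@H](O[Si](C)(C)C(C)(C)C)[C@@H](CO)C(C)(C)OC(C)=O)[C@](O[Si](C)(C)C)(C(C)=C)CC1=O | intermediate
17 | (2R,3R)-2-(2-acetoxypropan-2-yl)-3-(tert-butyldimethylsilyloxy)-3-[(5R)-2-methyl-3-oxo-5-(prop-1-en-2-yl)-5-(trimethylsilyloxy)cyclopent-1-en-1-yl]propanal | O=C[C@@H](C(C)(C)OC(C)=O)[C@@H](O[Si](C)(C)C(C)(C)C)C1=C(C)C(=O)C[C@@]1(O[Si](C)(C)C)C(C)=C | intermediate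
18 | (1R,6R,7R,8R)-11-acetoxy-6-(tert-butyldimethylsilyloxy)-8-hydroxy-1-(trimethylsilyloxy)guaia-4,10(14)-dien-3-one | O[C@@H]1CC(=C)[C@]2(O[Si](C)(C)C)CC(=O)C(C)=C2[C@H](O[Si](C)(C)C(C)(C)C)[C@@H]1C(C)(C)OC(C)=O | intermediate
19 | angelic acid ((Z)-2-methylbut-2-enoic acid) | C/C=C(/C)C(=O)O | starting material
20 | angelic 2,4,6-trichlorobenzoic anhydride | C/C=C(/C)C(=O)OC(=O)c1c(Cl)cc(Cl)cc1Cl | intermediate
21 | (1R,6R,7R,8R)-11-acetoxy-8-angeloyloxy-6-(tert-butyldimethylsilyloxy)-1-(trimethylsilyloxy)guaia-4,10(14)-dien-3-one | C/C=C(/C)C(=O)O[C@@H]1CC(=C)[C@]2(O[Si](C)(C)C)CC(=O)C(C)=C2[C@H](O[Si](C)(C)C(C)(C)C)[C@@H]1C(C)(C)OC(C)=O | intermediate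
22 | (1R,6R,7R,8R)-11-acetoxy-8-angeloyloxy-6-(tert-butyldimethylsilyloxy)-1-hydroxyguaia-4,10(14)-dien-3-one | C/C=C(/C)C(=O)O[C@@H]1CC(=C)[C@]2(O)CC(=O)C(C)=C2[C@H](O[Si](C)(C)C(C)(C)C)[C@@H]1C(C)(C)OC(C)=O | intermediate
23 | (1R,6R,7R,8R,10S)-11-acetoxy-8-angeloyloxy-6-(tert-butyldimethylsilyloxy)-1-hydroxyguai-4-en-3-one | C/C=C(/C)C(=O)O[C@@H]1C[C@H](C)[C@]2(O)CC(=O)C(C)=C2[C@H](O[Si](C)(C)C(C)(C)C)[C@@H]1C(C)(C)OC(C)=O | intermediate
24 | (1R,6R,7S,8R,10S)-11-acetoxy-8-angeloyloxy-1,6-dihydroxyguai-4-en-3-one | C/C=C(/C)C(=O)O[C@@H]1C[C@H](C)[C@]2(O)CC(=O)C(C)=C2[C@H](O)[C@@H]1C(C)(C)OC(C)=O | target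

Total step count: 17
Longest linear sequence: 16 steps (steps 1–5, then 7–17; step 6 makes the triflate separately)

Steps most likely to fail

Step 13. The ring may close through the alternative chair, in which the aldehyde oxygen lies anti to the pseudoaxial C6 silyl ether, so that facial selectivity at C8 is poor or reversed. The fallback sets out from aldehyde 17. The same Me2AlCl cyclisation is accepted with the opposite outcome, giving the C8-epimeric hydroazulenone alcohol F1. Mitsunobu esterification of F1 with angelic acid 19 (PPh3, DIAD, toluene, 0 °C → rt) then forms the ester with inversion at C8 instead of retention. This returns to the route at angelate 21, and step 14 is not needed.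

Step 10. Hydrogen abstraction may compete at the benzylic CH2 of the NAP ether, so that the protecting group is oxidised to an ester while C3 is only partly oxidised. The fallback sets out from bis-silyl ether 14 and changes the order of events so that no benzylic ether is present during the chromium oxidation. DDQ (CH2Cl2/pH 7 buffer) first removes the NAP group to give the cyclopentene primary alcohol F2. An excess of the CrO3–3,5-dimethylpyrazole complex (CH2Cl2, −20 °C), a known oxidant for alcohols and for allylic methylenes, then converts the C8 alcohol into the aldehyde and the C3 methylene into the ketone in one operation. This returns to the route at aldehyde 17, and steps 11 and 12 are skipped.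

Step 8. The C6 magnesium alkoxide may take up the neighbouring C11 acetyl group (1,3-acyl transfer), or the basic reagent may enolise the ketone, so that addition stalls or the acetate ends up on the wrong oxygen. The fallback sets out from hydroxy enone 10 and removes the alkoxide. TBSOTf and 2,6-lutidine (CH2Cl2, −78 °C) give the C6 silyl ether enone F3. The less basic organocerium reagent made from isopropenylmagnesium bromide 11 and CeCl3 (THF, −78 °C) then adds to the C1 ketone without chelation. Facial selectivity then rests on the allylic-strain conformer, with C6–H eclipsing the C4=C5 bond, in which the C7 residue should shield the same face as in the chelate; this is less secure than chelation control. The product is mono-silyl ether 13, from which the TMSOTf stage of step 9 continues to 14.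

Further compounds
F1 | step 13 | (1R,6R,7R,8S)-11-acetoxy-6-(tert-butyldimethylsilyloxy)-8-hydroxy-1-(trimethylsilyloxy)guaia-4,10(14)-dien-3-one (C8 epimer of 18) | O[C@H]1CC(=C)[C@]2(O[Si](C)(C)C)CC(=O)C(C)=C2[C@H](O[Si](C)(C)C(C)(C)C)[C@@H]1C(C)(C)OC(C)=O
F2 | step 10 | (1R)-2-[(1R,2R)-3-acetoxy-1-(tert-butyldimethylsilyloxy)-2-(hydroxymethyl)-3-methylbutyl]-3-methyl-1-(prop-1-en-2-yl)-1-(trimethylsilyloxy)cyclopent-2-ene | CC1=C([C@H](O[Si](C)(C)C(C)(C)C)[C@@H](CO)C(C)(C)OC(C)=O)[C@](O[Si](C)(C)C)(C(C)=C)CC1
F3 | step 8 | 2-[(1R,2R)-3-acetoxy-1-(tert-butyldimethylsilyloxy)-3-methyl-2-[(naphthalen-2-ylmethoxy)methyl]butyl]-3-methylcyclopent-2-en-1-one | CC1=C([C@H](O[Si](C)(C)C(C)(C)C)[C@@H](COCc2ccc3ccccc3c2)C(C)(C)OC(C)=O)C(=O)CC1
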